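**Plan**
1. Locants: flavone numbering (O1, C2–C8a; B ring C1'–C6'); C9 is the CH2 on C3, C10 the stereocentre, C11 the C(CH3)2OH carbon.
2. Retrosynthetic cuts, in order: C6–alkenyl (Suzuki), O1–C2 of the pyranone ring (cyclodehydration), C3–C9 of the oxepine ring (enolate alkylation), C2–C3 (aldol, then oxidation), O2'–C10 (Mitsunobu), C1'–CHO (formylation).
3. Enabling feature: C3 of the pyranone ring is the central carbon of a latent C2/C4 1,3-diketone, and C9 of the oxepine ring is a primary carbon beside C10. C3–C9 can therefore be closed by SN2 of a diketonate on a primary iodide before the pyranone exists.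
4. Forward order: B-ring ether (O2'–C10), then aldehyde, then the open diketone, then the oxepine ring (C3–C9), then the pyranone ring (O1–C2), then the C6 side chain and the free 4'-OH.
5. Stereochemistry: C10 (R) comes from methyl (S)-glycerate by Mitsunobu inversion and no later step breaks a bond at C10. The E alkene comes from syn hydroboration and a stereoretentive Suzuki coupling.

Key step: step 10

Remark: the iodides 10, 14, 15 and 16 carry the descriptor (S) at C10 only because CH2I outranks C(CH3)2OH; the spatial arrangement is that of (R)-9 and (R)-17. Compounds 14 (carbinol epimers) and 17 (C3 epimers and enol form) are carried as mixtures, because those centres are destroyed in steps 9 and 11.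

Step 1
Reactants: 1 4-bromoresorcinol
Product: 2 2-bromo-5-(triisopropylsilyloxy)phenol
Conditions: TIPSCl (1.0 equiv), imidazole, CH2Cl2, 0 °C
Reagents that add atoms: chlorotriisopropylsilane, CC(C)[Si](Cl)(C(C)C)C(C)C
Why: Regioselective phenol silylation, in which the bulky silyl chloride should take the unhindered hydroxyl para to bromine while the hydroxyl flanked by bromine is shielded.

Step 2
Reactants: 3 methyl (S)-glycerate
Product: 4 methyl (S)-3-(tert-butyldimethylsilyloxy)-2-hydroxypropanoate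
Conditions: TBSCl (1.05 equiv), imidazole, CH2Cl2, 0 °C
Reagents that add atoms: tert-butylchlorodimethylsilane, CC(C)(C)[Si](C)(C)Cl
Why: Selective silylation of the primary hydroxyl over the secondary, ester-deactivated one, leaving the C2 stereocentre untouched.

Step 3
Reactants: 2 2-bromo-5-(triisopropylsilyloxy)phenol; 4 methyl (S)-3-(tert-butyldimethylsilyloxy)-2-hydroxypropanoate
Product: 5 methyl (R)-2-[2-bromo-5-(triisopropylsilyloxy)phenoxy]-3-(tert-butyldimethylsilyloxy)propanoate
Conditions: PPh3, DIAD, toluene, 0 °C to rt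
Reagents that add atoms: none
Why: Mitsunobu etherification, in which the acidic ortho-bromophenol displaces the activated α-hydroxyl of the ester by SN2 with inversion (S to R), setting the future C10.

Step 4
Reactants: 5 methyl (R)-2-[2-bromo-5-(triisopropylsilyloxy)phenoxy]-3-(tert-butyldimethylsilyloxy)propanoate
Product: 6 (3R)-3-[2-bromo-5-(triisopropylsilyloxy)phenoxy]-4-(tert-butyldimethylsilyloxy)-2-methylbutan-2-ol
Conditions: MeMgBr (3.5 equiv), THF, –78 to 0 °C
Reagents that add atoms: methylmagnesium bromide, C[Mg]Br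
Why: Double Grignard addition to the α-aryloxy ester builds the dimethylcarbinol C11; addition outruns enolisation at low temperature, so C10 should keep its configuration, and the aryl bromide and both silyl ethers are inert.

Step 5
Reactants: 6 (3R)-3-[2-bromo-5-(triisopropylsilyloxy)phenoxy]-4-(tert-butyldimethylsilyloxy)-2-methylbutan-2-ol
Product: 9 2-{[(2R)-1,3-dihydroxy-3-methylbutan-2-yl]oxy}-4-(triisopropylsilyloxy)benzaldehyde, via aryllithium alkoxide 7 (not isolated), via silyl ether aldehyde 8 (not isolated)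
Conditions: n-BuLi (2.3 equiv), THF, –78 °C; DMF, –78 to 0 °C; then 2 M aq. HCl, rt
Reagents that add atoms: N,N-dimethylformamide, CN(C)C=O
Why: O-deprotonation and bromine–lithium exchange, formylation with DMF, and an acidic work-up that also cleaves the acid-labile primary TBS ether while the acid-stable aryl TIPS ether and the tertiary alcohol should persist.

Step 6
Reactants: 9 2-{[(2R)-1,3-dihydroxy-3-methylbutan-2-yl]oxy}-4-(triisopropylsilyloxy)benzaldehyde
Product: 10 2-{[(2S)-3-hydroxy-1-iodo-3-methylbutan-2-yl]oxy}-4-(triisopropylsilyloxy)benzaldehyde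
Conditions: PPh3, I2, imidazole, CH2Cl2, 0 °C to rt
Reagents that add atoms: iodine, II
Why: Appel-type iodination is selective for the primary hydroxyl, since the tertiary carbinol cannot be displaced under these conditions and no bond at C10 is involved.

Step 7
Reactants: 11 2',6'-dihydroxy-4'-methoxyacetophenone
Product: 12 1-[4-methoxy-2,6-bis(methoxymethoxy)phenyl]ethan-1-one
Conditions: NaH (2.5 equiv), MOMCl (2.5 equiv), DMF, 0 °C to rt
Reagents that add atoms: chloromethyl methyl ether, COCCl
Why: Williamson-type O-alkylation of both chelated phenols as MOM acetals keeps the A ring symmetric and releasable by acid.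

Step 8
Reactants: 12 1-[4-methoxy-2,6-bis(methoxymethoxy)phenyl]ethan-1-one; 10 2-{[(2S)-3-hydroxy-1-iodo-3-methylbutan-2-yl]oxy}-4-(triisopropylsilyloxy)benzaldehyde
Product: 14 3-hydroxy-3-[2-{[(2S)-3-hydroxy-1-iodo-3-methylbutan-2-yl]oxy}-4-(triisopropylsilyloxy)phenyl]-1-[4-methoxy-2,6-bis(methoxymethoxy)phenyl]propan-1-one (carbinol epimers), via lithium enolate 13 (not isolated)
Conditions: 12 (1.6 equiv), LiHMDS (1.5 equiv), THF, –78 °C; then 10; AcOH quench at –78 °C
Reagents that add atoms: none
Why: Directed aldol addition of the preformed lithium enolate to the non-enolisable aldehyde forms C2–C3 at –78 °C, where the hindered alkyl iodide and the tertiary hydroxyl are inert; the new carbinol centre is removed in step 9.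

Step 9
Reactants: 14 3-hydroxy-3-[2-{[(2S)-3-hydroxy-1-iodo-3-methylbutan-2-yl]oxy}-4-(triisopropylsilyloxy)phenyl]-1-[4-methoxy-2,6-bis(methoxymethoxy)phenyl]propan-1-one
Product: 15 1-[2-{[(2S)-3-hydroxy-1-iodo-3-methylbutan-2-yl]oxy}-4-(triisopropylsilyloxy)phenyl]-3-[4-methoxy-2,6-bis(methoxymethoxy)phenyl]propane-1,3-dione
Conditions: Dess–Martin periodinane (1.3 equiv), NaHCO3, CH2Cl2, 0 °C to rt
Reagents that add atoms: none
Why: Dess–Martin oxidation of the β-hydroxy ketone to the 1,3-diketone under buffered, non-basic conditions leaves the alkyl iodide, the MOM and silyl ethers and the tertiary alcohol alone, so the iodide never meets phosphine or sulfonyl reagents in the presence of the diketone.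

Step 10
Reactants: 15 1-[2-{[(2S)-3-hydroxy-1-iodo-3-methylbutan-2-yl]oxy}-4-(triisopropylsilyloxy)phenyl]-3-[4-methoxy-2,6-bis(methoxymethoxy)phenyl]propane-1,3-dione
Product: 17 (2R)-2-(2-hydroxypropan-2-yl)-4-[4-methoxy-2,6-bis(methoxymethoxy)benzoyl]-8-(triisopropylsilyloxy)-3,4-dihydro-1-benzoxepin-5(2H)-one (C4 epimers and enol form), via potassium diketonate 16 (not isolated)
Conditions: K2CO3 (3 equiv), butanone (0.01 M), 70 °C
Reagents that add atoms: none
Why: Carbonate deprotonates only the 1,3-diketone (the tertiary alcohol stays un-ionised), and the diketonate carbon C3 displaces iodide at the primary carbon C9 by SN2. The closest known reaction type is the C-alkylation of 1,3-diketones with alkyl iodides under carbonate/ketone-solvent conditions, used here intramolecularly. The oxepine ring closes in a 7-exo-tet mode, with the enolate double bond towards the A-ring carbonyl lying outside the forming ring. The only new stereocentre, C3 (benzoxepinone C4), is not controlled and need not be, because step 11 makes it sp2; C10 is a spectator, since neither its C–O nor its C–H bond is broken. The step needs C- over O-alkylation (the O-cyclised enol ether would also be seven-membered) and no oxetane formation; the soft iodide, the potassium-chelated U-shaped diketonate in a weakly ionising solvent, high dilution and a base too weak to ionise the tertiary alcohol are expected to secure this.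

Step 11
Reactants: 17 (2R)-2-(2-hydroxypropan-2-yl)-4-[4-methoxy-2,6-bis(methoxymethoxy)benzoyl]-8-(triisopropylsilyloxy)-3,4-dihydro-1-benzoxepin-5(2H)-one
Product: 19 oxepinoflavone silyl ether: (10R)-flavone bearing 5-OH and 7-OMe and 4'-OTIPS in which C3 is joined to O-2' through C9H2–C10H[C(CH3)2OH], via bis-phenol diketone 18 (not isolated)
Conditions: 3 M aq. HCl, THF, 50 °C
Reagents that add atoms: none
Why: Acid hydrolysis of both MOM acetals frees two equivalent phenols, either of which adds to the benzoxepinone carbonyl (C2) and dehydrates to the γ-pyranone (flavone cyclodehydration), giving one chromone and erasing the C3 centre; the aryl TIPS ether is acid-stable, and the tertiary alcohol, deactivated towards ionisation by the neighbouring aryloxy-bearing carbon, is expected to persist.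

Step 12
Reactants: 19 oxepinoflavone silyl ether (5-OH, 7-OMe, 4'-OTIPS, C6–H)
Product: 20 6-iodo derivative of 19
Conditions: BnMe3N·ICl2 (1.05 equiv), CaCO3, CH2Cl2–MeOH, rt
Reagents that add atoms: benzyltrimethylammonium dichloroiodate, C[N+](C)(C)Cc1ccccc1.Cl[I-]Cl
Why: Electrophilic aromatic iodination, in which the free hydrogen-bonded 5-OH directs iodine to its ortho carbon C6 (the established site for 5-hydroxy-7-alkoxyflavones under these buffered conditions), while the ether-only silylated B ring should not react without Lewis-acid activation.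

Step 13
Reactants: 21 3-methylbut-1-yne
Product: 22 (E)-4,4,5,5-tetramethyl-2-(3-methylbut-1-en-1-yl)-1,3,2-dioxaborolane
Conditions: pinacolborane, Cp2Zr(H)Cl (5 mol %), Et3N (10 mol %), neat, sealed tube, 60 °C
Reagents that add atoms: pinacolborane, B1OC(C)(C)C(C)(C)O1
Why: Zirconium-catalysed hydroboration of the terminal alkyne is a syn, anti-Markovnikov addition and should give only the (E)-alkenylboronate.

Step 14
Reactants: 20 6-iodo oxepinoflavone silyl ether; 22 (E)-4,4,5,5-tetramethyl-2-(3-methylbut-1-en-1-yl)-1,3,2-dioxaborolane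
Product: 23 6-[(E)-3-methylbut-1-enyl] oxepinoflavone silyl ether (4'-O-TIPS ether of the target)
Conditions: Pd(OAc)2 (5 mol %), SPhos (10 mol %), K3PO4, 1,4-dioxane–H2O, 80 °C
Reagents that add atoms: none
Why: Suzuki–Miyaura coupling of the di-ortho-substituted aryl iodide with the alkenylboronate proceeds with retention of the E geometry and tolerates the free 5-OH and tertiary alcohol; any premature loss of the silyl group only anticipates step 15.

Step 15
Reactants: 23 6-[(E)-3-methylbut-1-enyl] oxepinoflavone silyl ether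
Product: 24 CNP0216454.1
Conditions: TBAF (1.2 equiv), AcOH (1.2 equiv), THF, 0 °C
Reagents that add atoms: none
Why: Fluoride cleavage of the aryl silyl ether, buffered with acetic acid to keep the phenolic chromone away from base, should release the 4'-OH without touching any other group.

**Compound list**
1 | 4-bromoresorcinol | Oc1ccc(Br)c(O)c1 | starting material
2 | 2-bromo-5-(triisopropylsilyloxy)phenol | Oc1cc(O[Si](C(C)C)(C(C)C)C(C)C)ccc1Br | intermediate
3 | methyl (S)-glycerate | COC(=O)[C@@H](O)CO | starting material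
4 | methyl (S)-3-(tert-butyldimethylsilyloxy)-2-hydroxypropanoate | COC(=O)[C@@H](O)CO[Si](C)(C)C(C)(C)C | intermediate
5 | methyl (R)-2-[2-bromo-5-(triisopropylsilyloxy)phenoxy]-3-(tert-butyldimethylsilyloxy)propanoate | COC(=O)[C@H](Oc1cc(O[Si](C(C)C)(C(C)C)C(C)C)ccc1Br)CO[Si](C)(C)C(C)(C)C | intermediate
6 | (3R)-3-[2-bromo-5-(triisopropylsilyloxy)phenoxy]-4-(tert-butyldimethylsilyloxy)-2-methylbutan-2-ol | CC(C)(O)[C@H](Oc1cc(O[Si](C(C)C)(C(C)C)C(C)C)ccc1Br)CO[Si](C)(C)C(C)(C)C | intermediate
7 | aryllithium lithium alkoxide derived from 6 | [Li]OC(C)(C)[C@H](Oc1cc(O[Si](C(C)C)(C(C)C)C(C)C)ccc1[Li])CO[Si](C)(C)C(C)(C)C | intermediate (not isolated)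
8 | 2-{[(2R)-1-(tert-butyldimethylsilyloxy)-3-hydroxy-3-methylbutan-2-yl]oxy}-4-(triisopropylsilyloxy)benzaldehyde | CC(C)(O)[C@H](Oc1cc(O[Si](C(C)C)(C(C)C)C(C)C)ccc1C=O)CO[Si](C)(C)C(C)(C)C | intermediate (not isolated)
9 | 2-{[(2R)-1,3-dihydroxy-3-methylbutan-2-yl]oxy}-4-(triisopropylsilyloxy)benzaldehyde | CC(C)(O)[C@H](Oc1cc(O[Si](C(C)C)(C(C)C)C(C)C)ccc1C=O)CO | intermediate
10 | 2-{[(2S)-3-hydroxy-1-iodo-3-methylbutan-2-yl]oxy}-4-(triisopropylsilyloxy)benzaldehyde | CC(C)(O)[C@H](Oc1cc(O[Si](C(C)C)(C(C)C)C(C)C)ccc1C=O)CI | intermediate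
11 | 2',6'-dihydroxy-4'-methoxyacetophenone | CC(=O)c1c(O)cc(OC)cc1O | starting material
12 | 1-[4-methoxy-2,6-bis(methoxymethoxy)phenyl]ethan-1-one | CC(=O)c1c(OCOC)cc(OC)cc1OCOC | intermediate
13 | lithium enolate of 12 | [Li]OC(=C)c1c(OCOC)cc(OC)cc1OCOC | intermediate (not isolated)
14 | 3-hydroxy-3-[2-{[(2S)-3-hydroxy-1-iodo-3-methylbutan-2-yl]oxy}-4-(triisopropylsilyloxy)phenyl]-1-[4-methoxy-2,6-bis(methoxymethoxy)phenyl]propan-1-one (carbinol epimers) | CC(C)(O)[C@H](Oc1cc(O[Si](C(C)C)(C(C)C)C(C)C)ccc1C(O)CC(=O)c1c(OCOC)cc(OC)cc1OCOC)CI | intermediate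
15 | 1-[2-{[(2S)-3-hydroxy-1-iodo-3-methylbutan-2-yl]oxy}-4-(triisopropylsilyloxy)phenyl]-3-[4-methoxy-2,6-bis(methoxymethoxy)phenyl]propane-1,3-dione | CC(C)(O)[C@H](Oc1cc(O[Si](C(C)C)(C(C)C)C(C)C)ccc1C(=O)CC(=O)c1c(OCOC)cc(OC)cc1OCOC)CI | intermediate (key-step precursor)
16 | potassium diketonate of 15 | [K+].[O-]C(=CC(=O)c1ccc(O[Si](C(C)C)(C(C)C)C(C)C)cc1O[C@H](CI)C(C)(C)O)c1c(OCOC)cc(OC)cc1OCOC | intermediate (not isolated)
17 | (2R)-2-(2-hydroxypropan-2-yl)-4-[4-methoxy-2,6-bis(methoxymethoxy)benzoyl]-8-(triisopropylsilyloxy)-3,4-dihydro-1-benzoxepin-5(2H)-one (C4 epimers) | COCOc1cc(OC)cc(OCOC)c1C(=O)C1C[C@H](C(C)(C)O)Oc2cc(O[Si](C(C)C)(C(C)C)C(C)C)ccc2C1=O | intermediate (key-step product)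
18 | (2R)-4-(2,6-dihydroxy-4-methoxybenzoyl)-2-(2-hydroxypropan-2-yl)-8-(triisopropylsilyloxy)-3,4-dihydro-1-benzoxepin-5(2H)-one | COc1cc(O)c(C(=O)C2C[C@H](C(C)(C)O)Oc3cc(O[Si](C(C)C)(C(C)C)C(C)C)ccc3C2=O)c(O)c1 | intermediate (not isolated)
19 | oxepinoflavone silyl ether: (10R)-flavone with 5-OH, 7-OMe, 4'-OTIPS, C3 joined to O-2' through C9H2–C10H[C(CH3)2OH] | COc1cc2oc3c(c(=O)c2c(O)c1)C[C@H](C(C)(C)O)Oc1cc(O[Si](C(C)C)(C(C)C)C(C)C)ccc1-3 | intermediate
20 | 6-iodo derivative of 19 | COc1cc2oc3c(c(=O)c2c(O)c1I)C[C@H](C(C)(C)O)Oc1cc(O[Si](C(C)C)(C(C)C)C(C)C)ccc1-3 | intermediate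
21 | 3-methylbut-1-yne | CC(C)C#C | starting material
22 | (E)-4,4,5,5-tetramethyl-2-(3-methylbut-1-en-1-yl)-1,3,2-dioxaborolane | CC(C)/C=C/B1OC(C)(C)C(C)(C)O1 | intermediate
23 | 6-[(E)-3-methylbut-1-enyl] derivative of 19 (4'-O-TIPS ether of the target) | COc1cc2oc3c(c(=O)c2c(O)c1/C=C/C(C)C)C[C@H](C(C)(C)O)Oc1cc(O[Si](C(C)C)(C(C)C)C(C)C)ccc1-3 | intermediate
24 | CNP0216454.1: (10R)-5,4'-dihydroxy-7-methoxy-6-[(E)-3-methylbut-1-enyl]flavone with C3 joined to O-2' through C9H2–C10H[C(CH3)2OH] | COc1cc2oc3c(c(=O)c2c(O)c1/C=C/C(C)C)C[C@H](C(C)(C)O)Oc1cc(O)ccc1-3 | target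

**Count**
Total steps: 15. Longest linear sequence: 12 steps (steps 1, 3, 4, 5, 6, 8, 9, 10, 11, 12, 14, 15).

**Steps most likely to fail**

Step 10 (key ring closure). The diketonate may alkylate on oxygen to give the seven-membered enol ether, or may react so slowly at the β-branched, β-oxygenated iodide that decomposition takes over. The fallback sets out from 10 and comes back at 17. It closes the same C3–C9 bond from a simple aryl methyl ketone enolate, which as a lithium enolate alkylates iodides at carbon, and attaches the A ring afterwards. Aldehyde 10 with MeMgBr (THF, –78 °C) should give 1-[2-{[(2S)-3-hydroxy-1-iodo-3-methylbutan-2-yl]oxy}-4-(triisopropylsilyloxy)phenyl]ethan-1-ol F1, which Dess–Martin periodinane oxidises to the iodo methyl ketone F2. LiHMDS (1.05 equiv, THF, –78 °C to rt, high dilution) then closes (2R)-2-(2-hydroxypropan-2-yl)-8-(triisopropylsilyloxy)-3,4-dihydro-1-benzoxepin-5(2H)-one F3 by intramolecular enolate alkylation. The lithium enolate of F3 is added at –78 °C to 4-methoxy-2,6-bis(methoxymethoxy)benzaldehyde F4 (from purchasable 2,6-dihydroxy-4-methoxybenzaldehyde with NaH and MOMCl) to give the β-hydroxy ketone F5, and Dess–Martin oxidation of F5 returns 17.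

Step 12 (C6 iodination). The electrophile may spread to the oxygen-activated B ring (C3'/C5'), or a second iodine may enter at C8. The fallback sets out from 19 and comes back at 24. It deactivates the B ring with an acyl group before iodination. TBAF/AcOH removes the silyl group of 19 to give the 5,4'-diphenol F6. Pivaloyl chloride and Et3N (CH2Cl2, 0 °C) acylate only the 4'-OH, since the chelated 5-OH and the tertiary alcohol are unreactive, to give the 4'-O-pivalate F7. BnMe3N·ICl2/CaCO3 now has only the A-ring phenol to attack and should give the 6-iodo pivalate F8. Suzuki coupling of F8 with 22 gives the 6-alkenyl pivalate F9, and K2CO3 in MeOH cleaves the ester to give 24.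

Step 3 (Mitsunobu etherification). The activated glycerate may undergo β-elimination, or the hindered ortho-bromophenol may couple sluggishly, lowering conversion or enantiopurity. The fallback sets out from 4 (with 2) and comes back at 5. It replaces redox activation by sulfonate displacement. Tf2O and 2,6-lutidine (CH2Cl2, –78 °C) convert 4 into methyl (S)-3-(tert-butyldimethylsilyloxy)-2-(trifluoromethylsulfonyloxy)propanoate F10. The potassium phenoxide of 2 (K2CO3, MeCN, –20 °C to rt) then displaces the α-triflate by SN2 with inversion to give 5.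

**Further compounds**
F1 | step 10 | 1-[2-{[(2S)-3-hydroxy-1-iodo-3-methylbutan-2-yl]oxy}-4-(triisopropylsilyloxy)phenyl]ethan-1-ol (carbinol epimers) | CC(O)c1ccc(O[Si](C(C)C)(C(C)C)C(C)C)cc1O[C@H](CI)C(C)(C)O
F2 | step 10 | 1-[2-{[(2S)-3-hydroxy-1-iodo-3-methylbutan-2-yl]oxy}-4-(triisopropylsilyloxy)phenyl]ethan-1-one | CC(=O)c1ccc(O[Si](C(C)C)(C(C)C)C(C)C)cc1O[C@H](CI)C(C)(C)O
F3 | step 10 | (2R)-2-(2-hydroxypropan-2-yl)-8-(triisopropylsilyloxy)-3,4-dihydro-1-benzoxepin-5(2H)-one | O=C1CC[C@H](C(C)(C)O)Oc2cc(O[Si](C(C)C)(C(C)C)C(C)C)ccc21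
F4 | step 10 | 4-methoxy-2,6-bis(methoxymethoxy)benzaldehyde | COCOc1cc(OC)cc(OCOC)c1C=O
F5 | step 10 | (2R)-4-{hydroxy[4-methoxy-2,6-bis(methoxymethoxy)phenyl]methyl}-2-(2-hydroxypropan-2-yl)-8-(triisopropylsilyloxy)-3,4-dihydro-1-benzoxepin-5(2H)-one (epimers) | COCOc1cc(OC)cc(OCOC)c1C(O)C1C[C@H](C(C)(C)O)Oc2cc(O[Si](C(C)C)(C(C)C)C(C)C)ccc2C1=O
F6 | step 12 | desilylated 19 (5,4'-dihydroxy-7-methoxy oxepinoflavone, C6–H) | COc1cc2oc3c(c(=O)c2c(O)c1)C[C@H](C(C)(C)O)Oc1cc(O)ccc1-3
F7 | step 12 | 4'-O-pivalate of F6 | COc1cc2oc3c(c(=O)c2c(O)c1)C[C@H](C(C)(C)O)Oc1cc(OC(=O)C(C)(C)C)ccc1-3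
F8 | step 12 | 6-iodo 4'-O-pivalate | COc1cc2oc3c(c(=O)c2c(O)c1I)C[C@H](C(C)(C)O)Oc1cc(OC(=O)C(C)(C)C)ccc1-3
F9 | step 12 | 6-[(E)-3-methylbut-1-enyl] 4'-O-pivalate | COc1cc2oc3c(c(=O)c2c(O)c1/C=C/C(C)C)C[C@H](C(C)(C)O)Oc1cc(OC(=O)C(C)(C)C)ccc1-3
F10 | step 3 | methyl (S)-3-(tert-butyldimethylsilyloxy)-2-(trifluoromethylsulfonyloxy)propanoate | COC(=O)[C@@H](OS(=O)(=O)C(F)(F)F)CO[Si](C)(C)C(C)(C)C
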